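## Retrosynthetic overview

1. **Feature.** In flavone unit 1 (the apigenin half bound through its C4' oxygen), ring A carries oxygen at C5, C7 and C8a. At C4a it carries the three-carbon chain C4–C3–C2 that ends in ring B. This is an aroylacetyl-phloroglucinol, that is, an aryl-capped pentaketide chain folded by C-acylation.
2. **Last disconnections.** The three methyl ethers of unit 2 are removed last. Before that, O1–C2 of ring C of unit 1 is closed by cyclodehydration of a 2,4,6-trihydroxyphenyl 1,3-diketone; either ortho hydroxyl gives the same flavone.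
3. **Key disconnection.** C4a–C8a of ring A of unit 1 (identical with C4a–C5 by symmetry) is opened to a methyl 9-aryl-3,5,7,9-tetraoxononanoate. This ester is stored as its 4-hydroxy-2-pyrone lactone and released by Mg(OMe)2.
4. **Precursor.** The pyrone is cut at chain bond C8–C9 into the trianion of 6-acetonyl-4-hydroxy-2-pyrone (triacetic acid lactone plus one acetyl unit) and a methyl 4-aryloxybenzoate. The diaryl ether is cut into methyl 4-fluorobenzoate and 8-hydroxy-trimethylapigenin, made from trimethylapigenin by C8 iodination and borylation–oxidation.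
5. **Ring order.** Rings A, B and C of unit 2 and ring B of unit 1 are bought. Ring A of unit 1 is built in step 6 at the cost of the pyrone ring, and ring C of unit 1 in step 7.

Key step: step 6

Remark: the poly-β-carbonyl compounds 10 to 14 are drawn as keto tautomers although they should be largely enolised (14 also as its cyclic 2-hydroxyflavanone hemiketal), and all tautomers converge in the following steps; chain locants C1–C9 are those of nonanoate 13 (C1 = pyrone C2, C5 = pyrone C6, C9 = aryl ketone); the target has no stereocentre.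

## Route

Step 1
Reactants: 1 5,7-dimethoxy-2-(4-methoxyphenyl)-4H-chromen-4-one (4',5,7-trimethoxyflavone)
Product: 2 8-iodo-5,7-dimethoxy-2-(4-methoxyphenyl)-4H-chromen-4-one
Conditions: NIS (1.1 equiv), DMF, rt to 50 °C, dark
Reagents that add atoms: N-iodosuccinimide, O=C1CCC(=O)N1I
Why: Electrophilic aromatic iodination: ring A with its three oxygen donors is far more nucleophilic than the anisyl ring or C3, and with O5 alkylated the iodonium source should attack C8 (para to the 5-methoxy group, ortho to the 7-methoxy group and O1) rather than C6, which is wedged between two methoxy groups.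

Step 2
Reactants: 2 8-iodo-5,7-dimethoxy-2-(4-methoxyphenyl)-4H-chromen-4-one
Product: 4 8-hydroxy-5,7-dimethoxy-2-(4-methoxyphenyl)-4H-chromen-4-one, via 8-pinacolboronate 3 (not isolated)
Conditions: B2pin2, Pd(OAc)2 (5 mol %), SPhos (10 mol %), KOAc, 1,4-dioxane, 90 °C; then 30% aq H2O2, THF, 0 °C to rt
Reagents that add atoms: bis(pinacolato)diboron, CC1(C)OB(OC1(C)C)B1OC(C)(C)C(C)(C)O1 (boryl group of 3); hydrogen peroxide, OO (oxygen at C8 of 4)
Why: Miyaura borylation (oxidative addition of zerovalent palladium into the C8–I bond, acetate-assisted transmetalation, reductive elimination; the bulky biarylphosphine copes with the two ortho oxygen substituents) followed by the standard peroxide oxidation of an aryl boronate, in which the aryl group migrates from boron to oxygen so that the hydroxyl ends up exactly at C8, while the vinylogous-ester double bond C2=C3 is too electron-rich for nucleophilic epoxidation under these nearly neutral conditions.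

Step 3
Reactants: 4 8-hydroxy-5,7-dimethoxy-2-(4-methoxyphenyl)-4H-chromen-4-one; 5 methyl 4-fluorobenzoate
Product: 6 methyl 4-{[5,7-dimethoxy-2-(4-methoxyphenyl)-4-oxo-4H-chromen-8-yl]oxy}benzoate
Conditions: Cs2CO3, 5 (1.5 equiv), dry DMSO, 110 °C, Ar
Reagents that add atoms: none
Why: Nucleophilic aromatic substitution by addition–elimination: the caesium phenoxide of 4, the only free hydroxyl in the molecule, adds at C4 of 5 to a Meisenheimer adduct stabilised by the para ester and fluoride leaves, an electronically matched pairing of an electron-rich phenoxide and an electron-poor fluoroarene.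

Step 4
Reactants: 7 4-hydroxy-6-methyl-2H-pyran-2-one (triacetic acid lactone); 8 N-methoxy-N-methylacetamide
Product: 10 4-hydroxy-6-(2-oxopropyl)-2H-pyran-2-one (6-acetonyl-4-hydroxy-2-pyrone), via dilithio dianion 9 (not isolated)
Conditions: LiN(iPr)2 (2.2 equiv), THF, −78 to 0 °C; 8, −78 to 0 °C; 1 M HCl
Reagents that add atoms: lithium diisopropylamide, [Li+].CC(C)[N-]C(C)C (lithium of 9 only)
Why: Weinreb ketone synthesis on a dianion: after O4–H the vinylogous C6-methyl group is deprotonated, this last-formed carbanion is the most nucleophilic site of 9, and the lithium-chelated tetrahedral adduct with 8 holds until the acid quench, which rules out over-addition and proton transfer from the more acidic product.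

Step 5
Reactants: 10 4-hydroxy-6-(2-oxopropyl)-2H-pyran-2-one; 6 methyl 4-{[5,7-dimethoxy-2-(4-methoxyphenyl)-4-oxo-4H-chromen-8-yl]oxy}benzoate
Product: 12 4-hydroxy-6-[4-(4-{[5,7-dimethoxy-2-(4-methoxyphenyl)-4-oxo-4H-chromen-8-yl]oxy}phenyl)-2,4-dioxobutyl]-2H-pyran-2-one, via trilithio trianion 11 (not isolated)
Conditions: 10 (2.2 equiv), LiN(iPr)2 (6.6 equiv), THF, DMPU, −78 to 0 °C; 6 (1 equiv), THF, −78 °C to rt; 1 M HCl, 0 °C
Reagents that add atoms: lithium diisopropylamide, [Li+].CC(C)[N-]C(C)C (lithium of 11 only)
Why: Crossed Claisen aroylation of a polyanion, the reaction type known for trianions of 1,3,5-triketones and methyl benzoates: deprotonation at O4–H, at the doubly activated CH2 and last at the terminal CH3 leaves the terminal carbanion of 11 as the most reactive site, it attacks the non-enolisable ester 6 to form C8–C9, and the second equivalent of 11 takes up the acidic C8 proton of the product, so that no free amide base remains to metalate C3 of the flavone.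

Step 6
Reactants: 12 4-hydroxy-6-[4-(4-{[5,7-dimethoxy-2-(4-methoxyphenyl)-4-oxo-4H-chromen-8-yl]oxy}phenyl)-2,4-dioxobutyl]-2H-pyran-2-one
Product: 14 1-(4-{[5,7-dimethoxy-2-(4-methoxyphenyl)-4-oxo-4H-chromen-8-yl]oxy}phenyl)-3-(2,4,6-trihydroxyphenyl)propane-1,3-dione, via open-chain tetraketo ester 13 (not isolated)
Conditions: Mg(OMe)2 (8 equiv, commercial solution in MeOH), MeOH, reflux, Ar; then 1 M HCl, 0 °C
Reagents that add atoms: magnesium methoxide, [Mg+2].C[O-].C[O-] (methoxy group of 13 only, lost again in the ring closure)
Why: Methoxide from the magnesium alkoxide adds to the lactone carbonyl of 12 (pyrone C2, chain C1) and the ring opens to the magnesium-chelated tetraketo ester 13; its C6 carbon, the methylene between the C5 and C7 ketones, then attacks the ester carbon C1, methoxide leaves, and enolisation of the cyclohexanetrione gives the 2,4,6-trihydroxyphenyl ring with the aroylacetyl chain on the attacking carbon, which forms C4a–C8a of unit 1 (the same bond as C4a–C5 by symmetry). The closest known reaction type is the intramolecular Claisen (Dieckmann-type) C-acylation by which 3,5,7-triketo esters and 6-(2-oxoalkyl)-4-hydroxy-2-pyrones are turned into acylphloroglucinols with Mg(OMe)2 in methanol; 12 differs by one more β-carbonyl in the side chain. The one new ring closes in the 6-exo-trig mode at the ester carbonyl, and no stereocentre is created. The step needs chemoselectivity among four six-membered foldings, the Claisen closure C6 to C1 against the aldol closures C2 to C7, C4 to C9 and C8 to C3. Three features of the substrate favour the Claisen path: C1 to C5 stay locked in the pyronate until the lactone opens, so that C2 and C4 are not free donors and C3 is not an acceptor at the start; C7 and C9 are tied up as a magnesium 1,3-diketonate (C9 further deactivated by the para-aryloxy donor), which makes them poor aldol acceptors and C8 a poor donor; and C1 is the only carbonyl with a leaving group, so that its acylation product aromatises at once to a magnesium phenoxide and is withdrawn irreversibly, while aldol adducts can revert in dry methanol. Flavone unit 2 should survive because Mg(OMe)2 is a weak nucleophile, and even a reversible opening of its ring C can only reclose to the same flavone since O5 is methylated.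

Step 7
Reactants: 14 1-(4-{[5,7-dimethoxy-2-(4-methoxyphenyl)-4-oxo-4H-chromen-8-yl]oxy}phenyl)-3-(2,4,6-trihydroxyphenyl)propane-1,3-dione
Product: 15 2-(4-{[5,7-dimethoxy-2-(4-methoxyphenyl)-4-oxo-4H-chromen-8-yl]oxy}phenyl)-5,7-dihydroxy-4H-chromen-4-one
Conditions: H2SO4 (cat.), AcOH, 95 °C
Reagents that add atoms: none
Why: Acid-catalysed cyclodehydration of a 2-hydroxyaryl 1,3-diketone, the closing stage of a Baker–Venkataraman flavone synthesis: an ortho phenol adds to the protonated aryl ketone carbon (6-exo-trig, O1–C2), water is lost to give the aromatic pyranone, the two ortho hydroxyls are equivalent so that only one flavone can form, and the methyl ether at O5 of unit 2 keeps that unit from Wessely–Moser isomerisation.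

Step 8
Reactants: 15 2-(4-{[5,7-dimethoxy-2-(4-methoxyphenyl)-4-oxo-4H-chromen-8-yl]oxy}phenyl)-5,7-dihydroxy-4H-chromen-4-one
Product: 16 lanaroflavone, 8-[4-(5,7-dihydroxy-4-oxo-4H-chromen-2-yl)phenoxy]-5,7-dihydroxy-2-(4-hydroxyphenyl)-4H-chromen-4-one
Conditions: BBr3 (12 equiv), CH2Cl2, −78 °C to rt; then ice-water
Reagents that add atoms: none
Why: Lewis acid ether cleavage: BBr3 binds each methoxy oxygen and bromide removes the methyl group by SN2, the diaryl ether has no sp3 carbon to lose and stays intact, and the anhydrous low-temperature conditions avoid the hydrolytic opening of ring C that in hot HI or molten pyridinium chloride would trigger a Wessely–Moser shift of the aryloxy group from C8 to C6.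

## Compound list

1 | 5,7-dimethoxy-2-(4-methoxyphenyl)-4H-chromen-4-one (4',5,7-trimethoxyflavone) | COc1ccc(cc1)-c1cc(=O)c2c(OC)cc(OC)cc2o1 | starting material
2 | 8-iodo-5,7-dimethoxy-2-(4-methoxyphenyl)-4H-chromen-4-one | COc1ccc(cc1)-c1cc(=O)c2c(OC)cc(OC)c(I)c2o1 | intermediate
3 | 5,7-dimethoxy-2-(4-methoxyphenyl)-8-(4,4,5,5-tetramethyl-1,3,2-dioxaborolan-2-yl)-4H-chromen-4-one | COc1ccc(cc1)-c1cc(=O)c2c(OC)cc(OC)c(B3OC(C)(C)C(C)(C)O3)c2o1 | intermediate
4 | 8-hydroxy-5,7-dimethoxy-2-(4-methoxyphenyl)-4H-chromen-4-one | COc1ccc(cc1)-c1cc(=O)c2c(OC)cc(OC)c(O)c2o1 | intermediate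
5 | methyl 4-fluorobenzoate | COC(=O)c1ccc(F)cc1 | starting material
6 | methyl 4-{[5,7-dimethoxy-2-(4-methoxyphenyl)-4-oxo-4H-chromen-8-yl]oxy}benzoate | COC(=O)c1ccc(Oc2c(OC)cc(OC)c3c(=O)cc(oc23)-c2ccc(OC)cc2)cc1 | intermediate
7 | 4-hydroxy-6-methyl-2H-pyran-2-one (triacetic acid lactone) | Cc1cc(O)cc(=O)o1 | starting material
8 | N-methoxy-N-methylacetamide | CC(=O)N(C)OC | starting material
9 | dilithium salt of 7 (4-oxide and C6-methylene carbanion) | [Li+].[Li+].[CH2-]c1cc([O-])cc(=O)o1 | intermediate
10 | 4-hydroxy-6-(2-oxopropyl)-2H-pyran-2-one | CC(=O)Cc1cc(O)cc(=O)o1 | intermediate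
11 | trilithium salt of 10 (4-oxide, internal CH and terminal CH2 carbanions) | [Li+].[Li+].[Li+].[CH2-]C(=O)[CH-]c1cc([O-])cc(=O)o1 | intermediate
12 | 4-hydroxy-6-[4-(4-{[5,7-dimethoxy-2-(4-methoxyphenyl)-4-oxo-4H-chromen-8-yl]oxy}phenyl)-2,4-dioxobutyl]-2H-pyran-2-one | O=C(CC(=O)Cc1cc(O)cc(=O)o1)c1ccc(Oc2c(OC)cc(OC)c3c(=O)cc(oc23)-c2ccc(OC)cc2)cc1 | intermediate
13 | methyl 9-(4-{[5,7-dimethoxy-2-(4-methoxyphenyl)-4-oxo-4H-chromen-8-yl]oxy}phenyl)-3,5,7,9-tetraoxononanoate (present as its magnesium chelate) | COC(=O)CC(=O)CC(=O)CC(=O)CC(=O)c1ccc(Oc2c(OC)cc(OC)c3c(=O)cc(oc23)-c2ccc(OC)cc2)cc1 | intermediate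
14 | 1-(4-{[5,7-dimethoxy-2-(4-methoxyphenyl)-4-oxo-4H-chromen-8-yl]oxy}phenyl)-3-(2,4,6-trihydroxyphenyl)propane-1,3-dione | O=C(CC(=O)c1c(O)cc(O)cc1O)c1ccc(Oc2c(OC)cc(OC)c3c(=O)cc(oc23)-c2ccc(OC)cc2)cc1 | intermediate
15 | 2-(4-{[5,7-dimethoxy-2-(4-methoxyphenyl)-4-oxo-4H-chromen-8-yl]oxy}phenyl)-5,7-dihydroxy-4H-chromen-4-one | O=c1cc(-c2ccc(Oc3c(OC)cc(OC)c4c(=O)cc(-c5ccc(OC)cc5)oc34)cc2)oc2cc(O)cc(O)c12 | intermediate
16 | lanaroflavone | O=c1cc(-c2ccc(Oc3c(O)cc(O)c4c(=O)cc(-c5ccc(O)cc5)oc34)cc2)oc2cc(O)cc(O)c12 | target

## Step count and risks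

Total step count: 8. Longest linear sequence: 7 (steps 1, 2, 3, 5, 6, 7, 8); step 4 is the side branch.

**First risk, step 6.**
- The chain may misfold by aldol addition and dehydration instead of C-acylation. This can happen after ring opening, or from pyrone C5 onto the aryl ketone before the lactone opens.
- Methoxide may also cleave the 1,3-diketone by retro-Claisen reaction during the reflux.
- In the fallback, ring A of unit 1 is bought rather than folded.
- Setting out from 6, saponification (LiOH, THF–H2O, then acid) should give 4-{[5,7-dimethoxy-2-(4-methoxyphenyl)-4-oxo-4H-chromen-8-yl]oxy}benzoic acid F1.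
- Oxalyl chloride with catalytic DMF in CH2Cl2 should then give 4-{[5,7-dimethoxy-2-(4-methoxyphenyl)-4-oxo-4H-chromen-8-yl]oxy}benzoyl chloride F2.
- F2 is added at −78 °C to commercial 2',4',6'-trihydroxyacetophenone that has been fully deprotonated with excess LiN(SiMe3)2 in THF.
- The methyl ketone enolate is then the most nucleophilic site and is aroylated (the direct variant of the Baker–Venkataraman sequence).
- Acid work-up should deliver 14, where the route is rejoined.

**Second risk, step 5.**
- The third deprotonation may be incomplete, or the polylithium salt may dissolve poorly.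
- Proton transfer may outrun acylation.
- The carbanion may add to C2 or C4 of the flavone instead of the ester.
- The fallback cuts the chain at C6–C7 instead of C8–C9, so that only the dianion is needed.
- Setting out from 6, crossed Claisen condensation with the lithium enolate of methyl acetate (LiN(iPr)2, MeOAc, THF, −78 to 0 °C) should give methyl 3-(4-{[5,7-dimethoxy-2-(4-methoxyphenyl)-4-oxo-4H-chromen-8-yl]oxy}phenyl)-3-oxopropanoate F3.
- F3 is shielded in the flask as its lithium enolate and then acylates the dianion 9 (made from 7 as in step 4) at the exocyclic carbanion (THF, 0 °C to rt).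
- This is the known acylation of polyanions by salts of β-keto esters. Acid quench should give 12, where the route is rejoined.

**Third risk, step 3.**
- Addition of the doubly ortho-substituted phenoxide to a fluoroarene activated by only one ester may be sluggish.
- The phenoxide may instead attack the ester carbonyl or its methyl group.
- The electron-rich phenoxide may be oxidised by air at high temperature.
- The fallback replaces addition–elimination by metal-free aryl transfer from a diaryliodonium salt.
- Commercial methyl 4-iodobenzoate is oxidised with mCPBA and TsOH·H2O in MeCN and treated with 1,3,5-trimethoxybenzene. This should give [4-(methoxycarbonyl)phenyl](2,4,6-trimethoxyphenyl)iodonium 4-methylbenzenesulfonate F4.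
- Setting out from 4, treatment with F4 and K2CO3 in MeCN at 50 °C should transfer the electron-poorer aryl group to O8 by ligand coupling at iodine. This gives 6, where the route is rejoined.

## Further compounds

F1 | step 6 | 4-{[5,7-dimethoxy-2-(4-methoxyphenyl)-4-oxo-4H-chromen-8-yl]oxy}benzoic acid | OC(=O)c1ccc(Oc2c(OC)cc(OC)c3c(=O)cc(oc23)-c2ccc(OC)cc2)cc1
F2 | step 6 | 4-{[5,7-dimethoxy-2-(4-methoxyphenyl)-4-oxo-4H-chromen-8-yl]oxy}benzoyl chloride | ClC(=O)c1ccc(Oc2c(OC)cc(OC)c3c(=O)cc(oc23)-c2ccc(OC)cc2)cc1
F3 | step 5 | methyl 3-(4-{[5,7-dimethoxy-2-(4-methoxyphenyl)-4-oxo-4H-chromen-8-yl]oxy}phenyl)-3-oxopropanoate | COC(=O)CC(=O)c1ccc(Oc2c(OC)cc(OC)c3c(=O)cc(oc23)-c2ccc(OC)cc2)cc1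
F4 | step 3 | [4-(methoxycarbonyl)phenyl](2,4,6-trimethoxyphenyl)iodonium 4-methylbenzenesulfonate | COC(=O)c1ccc(cc1)[I+]c1c(OC)cc(OC)cc1OC.Cc1ccc(cc1)S(=O)(=O)[O-]
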